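**Strategy.** The target is cut at the C4–C5 bond of its heptadecenyl chain (numbered from the ring), in the middle of the unbranched heptamethylene tether that separates the resorcinol ring from the C8=C9 Z-olefin and the C11 carbinol. The key step exploits exactly this feature: both carbons are primary and unactivated, so a B-alkyl-9-BBN, made in the flask from a terminal butenyl arene, is joined to an unprotected (Z)-homoallylic alcohol carrying a primary chloride by an alkyl–alkyl Suzuki–Miyaura coupling. The chloride partner comes from (S)-1,2-epoxyoctane by alkynylation and Lindlar reduction, so stereocentre and olefin geometry are fixed before the union; a final debenzylation gives the target.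

Key step: step 4

Remark: the carbinol centre of the target is S by the CIP rules; (S)-1,2-epoxyoctane and 3,5-bis(benzyloxy)benzyl bromide are taken as commercially available, and 9-BBN is used as its commercial dimer.

**Step 1**
Reactants: 1 3,5-bis(benzyloxy)benzyl bromide; 2 allylmagnesium bromide
Product: 3 1,3-bis(benzyloxy)-5-(but-3-en-1-yl)benzene
Conditions: 2 (1.3 equiv, 1.0 M in Et2O), THF, 0 °C to rt; aq NH4Cl
Reagents that add atoms: none
Why: Uncatalysed SN2-type coupling of an allyl Grignard reagent with a benzylic bromide is fast, and the aryl benzyl ethers are inert to the Grignard reagent; no stereocentre is involved.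

**Step 2**
Reactants: 4 5-chloropent-1-yne; 5 (S)-1,2-epoxyoctane
Product: 7 (S)-1-chlorotridec-4-yn-7-ol, via lithium 5-chloropent-1-ynide 6 (not isolated)
Conditions: 4 (1.5 equiv), n-BuLi, THF, −78 °C; BF3·OEt2, −78 °C; then 5 (1.0 equiv), −78 °C; H2O
Reagents that add atoms: none
Why: In this Yamaguchi–Hirao alkynylation the BF3-activated terminal epoxide is opened by the acetylide at its unsubstituted CH2 in an SN2 manner, so the C–O stereocentre of 5 is untouched and becomes the (S)-carbinol, while the primary chloride is inert to the acetylide at −78 °C.

**Step 3**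
Reactants: 7 (S)-1-chlorotridec-4-yn-7-ol
Product: 8 (4Z,7S)-1-chlorotridec-4-en-7-ol
Conditions: H2 (1 atm), Lindlar catalyst (Pd/CaCO3, Pb-poisoned), quinoline, EtOAc, rt, stopped after 1 equiv of H2
Reagents that add atoms: none
Why: Lindlar semihydrogenation delivers both hydrogens syn on the poisoned palladium surface and should give the Z-olefin, with quinoline suppressing over-reduction and the alkyl chloride and carbinol centre untouched.

**Step 4**
Reactants: 3 1,3-bis(benzyloxy)-5-(but-3-en-1-yl)benzene; 8 (4Z,7S)-1-chlorotridec-4-en-7-ol
Product: 10 (7S,9Z)-17-[3,5-bis(benzyloxy)phenyl]heptadec-9-en-7-ol, via B-alkyl-9-BBN borane 9 (not isolated)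
Conditions: 3 (1.4 equiv), 9-BBN dimer (1.3 equiv B–H), dioxane, rt; then 8 (1.0 equiv), Pd2(dba)3 (5 mol %), PCy3 (20 mol %), CsOH·H2O (2.2 equiv), dioxane, 90 °C
Reagents that add atoms: none
Why: Anti-Markovnikov hydroboration of the terminal olefin of 3 with 9-BBN places boron on the terminal carbon (the future C4 of the chain) and is complete before 8 is added, with 3 in slight excess over B–H so that no borane is left to touch the Z-olefin of 8. Pd(0)/PCy3 then inserts into the primary C–Cl bond of 8 by an SN2-type oxidative addition, the hydroxide-activated borate transmetalates its primary alkyl group, and reductive elimination forms the C(sp3)–C(sp3) bond. The closest known reaction type is the alkyl–alkyl Suzuki–Miyaura coupling of unactivated primary alkyl chlorides bearing β-hydrogens with B-alkyl-9-BBN reagents under Pd2(dba)3/PCy3/CsOH·H2O. No ring is closed and no stereocentre is formed; the C7 carbinol of 8 (C11 of the target) and the Z-olefin are spectators. The step needs cross-coupling to outrun β-hydride elimination, which the bulky electron-rich PCy3 should secure, and tolerance of the free hydroxyl, which the aqueous-hydroxide medium should provide with one extra equivalent of CsOH. The olefin lies three carbons from the palladated carbon, so only strained 4-exo or 5-endo insertions are open to it and cyclisation should not compete.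

**Step 5**
Reactants: 10 (7S,9Z)-17-[3,5-bis(benzyloxy)phenyl]heptadec-9-en-7-ol
Product: 11 5-[(8Z,11S)-11-hydroxyheptadec-8-en-1-yl]benzene-1,3-diol
Conditions: BCl3 (5 equiv, 1 M in CH2Cl2), pentamethylbenzene (6 equiv), CH2Cl2, −78 °C; CHCl3/MeOH quench at −78 °C, then H2O
Reagents that add atoms: none
Why: Lewis-acid debenzylation of aryl benzyl ethers with BCl3 at −78 °C, with pentamethylbenzene trapping the benzyl cation by Friedel–Crafts alkylation, should spare the electron-rich resorcinol ring and the Z-olefin; the secondary alcohol is regenerated from its borate on quench and the stereocentre is not involved.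

**Compound list**
1 | 3,5-bis(benzyloxy)benzyl bromide | BrCc1cc(OCc2ccccc2)cc(OCc2ccccc2)c1 | starting material
2 | allylmagnesium bromide | C=CC[Mg]Br | starting material
3 | 1,3-bis(benzyloxy)-5-(but-3-en-1-yl)benzene | C=CCCc1cc(OCc2ccccc2)cc(OCc2ccccc2)c1 | intermediate
4 | 5-chloropent-1-yne | C#CCCCCl | starting material
5 | (S)-1,2-epoxyoctane ((S)-2-hexyloxirane) | CCCCCC[C@H]1CO1 | starting material
6 | lithium 5-chloropent-1-ynide | [Li]C#CCCCCl | intermediate
7 | (S)-1-chlorotridec-4-yn-7-ol | CCCCCC[C@H](O)CC#CCCCCl | intermediate
8 | (4Z,7S)-1-chlorotridec-4-en-7-ol | CCCCCC[C@H](O)C/C=C\CCCCl | intermediate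
9 | 9-{4-[3,5-bis(benzyloxy)phenyl]butyl}-9-borabicyclo[3.3.1]nonane | C(CCCc1cc(OCc2ccccc2)cc(OCc3ccccc3)c1)B4C5CCCC4CCC5 | intermediate
10 | (7S,9Z)-17-[3,5-bis(benzyloxy)phenyl]heptadec-9-en-7-ol | CCCCCC[C@H](O)C/C=C\CCCCCCCc1cc(OCc2ccccc2)cc(OCc2ccccc2)c1 | intermediate
11 | 5-[(8Z,11S)-11-hydroxyheptadec-8-en-1-yl]benzene-1,3-diol | CCCCCC[C@H](O)C/C=C\CCCCCCCc1cc(O)cc(O)c1 | target

**Step count.** Total: 5 steps. Longest linear sequence: 4 steps (steps 2, 3, 4, 5 from epoxide 5).

**Steps most likely to fail**

Step 4 (key coupling). Oxidative addition into the primary C–Cl bond may be sluggish. β-Hydride elimination from the alkylpalladium, and Pd–H-mediated Z→E isomerisation or migration of the olefin at 90 °C, could then gain ground, as could hydroxide-induced protodeboronation of the borane.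
Fallback: a copper-catalysed Grignard alkylation of Kochi type, setting out from 3 and 8 and returning at 10.
- Borane 9, made from 3 as before, is oxidised in the flask (NaOH, H2O2) to 4-[3,5-bis(benzyloxy)phenyl]butan-1-ol F1.
- An Appel reaction (CBr4, PPh3, CH2Cl2) should give 1,3-bis(benzyloxy)-5-(4-bromobutyl)benzene F2.
- Magnesium in THF converts F2 into {4-[3,5-bis(benzyloxy)phenyl]butyl}magnesium bromide F3.
- In parallel, a Finkelstein exchange (NaI, acetone, reflux) turns 8 into (4Z,7S)-1-iodotridec-4-en-7-ol F4.
- F4 is treated with 2.3 equiv of F3 and Li2CuCl4 (3 mol %) in THF at −30 to 0 °C. The first equivalent of F3 deprotonates the hydroxyl, the second is alkylated at the primary iodide, and 10 should result.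

Step 5 (debenzylation). If cation trapping is incomplete, the liberated and very electron-rich resorcinol ring may be C-benzylated. If the mixture warms before the quench, Lewis-acid ionisation or chlorination at the homoallylic carbinol or HCl addition to the olefin may occur.
Fallback: reductive instead of Lewis-acidic cleavage, from 10 directly to 11. Sodium in liquid NH3/THF at −78 °C, followed by solid NH4Cl, should cleave both aryl benzyl ethers by electron transfer. The isolated Z-olefin and the phenoxide ring are not reduced under these conditions. This fallback makes no new compound (F0).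

Step 3 (semihydrogenation). Over-reduction to the saturated chain and Z→E isomerisation on the catalyst surface would give contaminants that are hard to separate from 8.
Fallback: a non-hydrogenative copper hydride semireduction, from 7 to 8. (IPr)CuCl (2 mol %), NaOt-Bu (cat.), polymethylhydrosiloxane and i-BuOH in toluene at rt to 45 °C should effect syn-hydrocupration of the alkyne and protonolysis of the alkenylcopper. Olefins are not reduced by the copper hydride, so over-reduction is excluded, and the alkyl chloride and free hydroxyl are tolerated. This fallback makes no new compound (F0).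

**Further compounds**
F1 | step 4 | 4-[3,5-bis(benzyloxy)phenyl]butan-1-ol | OCCCCc1cc(OCc2ccccc2)cc(OCc2ccccc2)c1
F2 | step 4 | 1,3-bis(benzyloxy)-5-(4-bromobutyl)benzene | BrCCCCc1cc(OCc2ccccc2)cc(OCc2ccccc2)c1
F3 | step 4 | {4-[3,5-bis(benzyloxy)phenyl]butyl}magnesium bromide | Br[Mg]CCCCc1cc(OCc2ccccc2)cc(OCc2ccccc2)c1
F4 | step 4 | (4Z,7S)-1-iodotridec-4-en-7-ol | CCCCCC[C@H](O)C/C=C\CCCI
F0 | step 5 | none | none
F0 | step 3 | none | none
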